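**Strategy.** Each chromanone is cut at O1–C8a and C4–C4a, so both phloroglucinol rings A arrive as 3,5-bis(benzyloxy)benzyne. The key step exploits the 1,3-relationship of O1 and C4 across C2–C3 in each pyranone ring C: a potassium alkoxide on C2 adds to the aryne, and the aryl anion formed ortho to it acylates on the neighbouring amide carbon C4. This closes both rings C (four bonds) in one operation. The precursor is an acyclic (2S,3S)-2,3-bis[(S)-aryl(hydroxy)methyl]succinic bis(morpholide) that already carries C2, C3, C3'' and C2''. It comes from two Evans syn-aldol reactions on one succinyl bis(oxazolidinone), through a cis-fused dilactone.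

Key step: step 6

Remark on numbering: flavanone locants are used (ring A = phloroglucinol ring, ring C = pyranone ring); unprimed locants belong to the 4-methoxyphenyl half, doubly primed locants to the 4-hydroxyphenyl half.

Remark on stereochemistry: a syn-aldol unit O–C2–C3–C4(=O) that closes with retention at C2 gives a 2,3-cis chromanone. The all-S target therefore corresponds to two Evans syn-aldols of the same sense, and to the exo,exo cis-fused dilactone 9.

Assumption: 3,5-bis(benzyloxy)phenol is taken as a commercial starting material.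

**Step 1**
Reactants: 1 succinyl chloride; 2 (S)-4-benzyl-1,3-oxazolidin-2-one (2 equiv)
Product: 3 (4S,4'S)-3,3'-butanedioylbis(4-benzyl-1,3-oxazolidin-2-one)
Conditions: 2, n-BuLi, THF, −78 °C; then 1 (0.5 equiv), −78 → 0 °C
Reagents that add atoms: none
Why: N-acylation of the lithiated oxazolidinone by both acid chloride groups (imide formation) should give the symmetric bis-imide; no stereocentre is formed and the auxiliary centre is not touched.

**Step 2**
Reactants: 3 bis-imide; 4 4-methoxybenzaldehyde; 5 4-(benzyloxy)benzaldehyde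
Product: 9 (3S,3aS,6S,6aS)-3-[4-(benzyloxy)phenyl]-6-(4-methoxyphenyl)tetrahydro-1H,3H-furo[3,4-c]furan-1,4-dione (exo,exo cis-fused dilactone), via boron mono-aldolate 6 (not isolated), via boron bis-aldolate 7 (not isolated), via diol bis-imide 8 (not isolated)
Conditions: Bu2BOTf (1.05 equiv), iPr2NEt, CH2Cl2, 0 °C; 4 (1.0 equiv), −78 → −10 °C; Bu2BOTf (1.2 equiv), iPr2NEt, −10 → 0 °C; 5 (1.3 equiv), −78 → 0 °C; pH 7 buffer, MeOH, H2O2, 0 °C; DMAP (cat.), CH2Cl2, rt
Reagents that add atoms: none
Why: Two Evans syn-aldol reactions in sequence: each Z-dibutylboron imide enolate should react through a chair-like Zimmerman–Traxler transition state on the enolate face left open by the (S)-benzyl group, which sets the alpha carbon and its carbinol carbon as S,S in each half (C3/C2 with 4, then C3''/C2'' with 5; the already substituted alpha carbon is not re-enolised), and after work-up each hydroxyl attacks the distal imide carbonyl (5-exo-trig gamma-lactonisation), expelling both auxiliaries and locking the four centres in the dilactone.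

**Step 3**
Reactants: 9 dilactone
Product: 10 (2S,3S)-2-[(S)-[4-(benzyloxy)phenyl](hydroxy)methyl]-3-[(S)-hydroxy(4-methoxyphenyl)methyl]-1,4-di(morpholin-4-yl)butane-1,4-dione
Conditions: morpholine (6 equiv), AlMe3 (5 equiv), CH2Cl2, 0 °C → rt; aq. Rochelle salt
Reagents that add atoms: morpholine C1COCCN1
Why: Weinreb-type aminolysis by dimethylaluminium morpholide should open both gamma-lactones by acyl–oxygen cleavage, so none of the four stereocentres is at a reacting atom and all are retained; the morpholide is chosen because a neighbouring alkoxide cannot expel it, which blocks relactonisation under base.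

**Step 4**
Reactants: 11 3,5-bis(benzyloxy)phenol
Product: 12 2-bromo-3,5-bis(benzyloxy)phenol
Conditions: NBS (1.0 equiv), iPr2NH (10 mol %), CH2Cl2, −78 → 0 °C
Reagents that add atoms: N-bromosuccinimide O=C1CCC(=O)N1Br
Why: Amine-mediated ortho-selective electrophilic bromination of a phenol (the N-bromoamine is delivered through hydrogen bonding to the OH) should place bromine at C2, which is also para to a benzyloxy group; no stereocentre is involved.

**Step 5**
Reactants: 12 2-bromo-3,5-bis(benzyloxy)phenol
Product: 15 3,5-bis(benzyloxy)-2-(trimethylsilyl)phenyl trifluoromethanesulfonate, via aryl trimethylsilyl ether 13 (not isolated), via lithium 2-silylphenoxide 14 (not isolated)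
Conditions: HMDS, THF, 65 °C, then evaporation; n-BuLi, THF, −100 °C; Tf2O, −100 °C → rt
Reagents that add atoms: hexamethyldisilazane C[Si](C)(C)N[Si](C)(C)C; trifluoromethanesulfonic anhydride O=S(=O)(OS(=O)(=O)C(F)(F)F)C(F)(F)F
Why: O-silylation, bromine–lithium exchange, 1,3-retro-Brook O→C silyl shift and O-triflation of the resulting phenoxide form the standard one-pot route to ortho-(trimethylsilyl)aryl triflate aryne precursors; exchange at −100 °C should outrun benzylic deprotonation.

**Step 6**
Reactants: 10 bis(morpholide) diol; 15 aryne precursor (3 equiv)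
Product: 19 (2S,3S)-5,7-bis(benzyloxy)-3-[(2S,3S)-5,7-bis(benzyloxy)-2-[4-(benzyloxy)phenyl]-4-oxochroman-3-yl]-2-(4-methoxyphenyl)chroman-4-one, via dipotassium dialkoxide 16 (not isolated), via 3,5-bis(benzyloxy)benzyne 17 (not isolated), via dipotassium bis-hemiaminalate 18 (not isolated)
Conditions: KH (2.1 equiv), THF, 0 °C; then KF (6 equiv), 18-crown-6, slow addition of 15, THF, 0 °C → rt; AcOH, H2O, 0 °C
Reagents that add atoms: none
Why: Proposed new method: each potassium alkoxide of 16 should add to aryne 17 at the aryne carbon meta to the 3-benzyloxy group (inductive and distortion control), which places the aryl carbanion ortho to both the new ether oxygen and that benzyloxy group, and this carbanion adds to the proximal morpholine amide carbonyl to give a tetrahedral hemiaminalate that releases the ketone only on the acidic quench; the closest known reaction types are the fluoride-mediated annulation of arynes with methyl salicylates to xanthones (aryl ether formation, then intramolecular acyl capture) and the Parham cycloacylation of ortho-metalated aryl ethers onto carboxylic acid derivatives, neither shown for an aliphatic beta-hydroxy amide. Each ring C closes by 6-exo-trig attack of the aryl carbanion on the amide carbon, which is favoured over 7-membered attack on the distal amide. No new stereocentre is created: C2 and C2'' keep their C–O bonds, and C3 and C3'' should not be enolised because the C4 carbonyls stay masked as amide or hemiaminalate while base is present, so the (2S,3S,2''S,3''S) array of 10 is carried over unchanged. The step needs carbonyl capture to outrun protonation of the aryl anion, which the preformed aprotic dialkoxide secures, and it needs the alkoxides not to relactonise, which the non-leaving morpholide secures.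

**Step 7**
Reactants: 19 pentabenzyl ether
Product: 20 Sikokianin A
Conditions: H2 (1 atm), Pd/C, THF–MeOH, rt
Reagents that add atoms: none
Why: Hydrogenolysis of the five benzyl aryl ethers under neutral conditions should leave the aryl methyl ether, both ketones and the four stereocentres untouched, since no acid or base is present to enolise C3/C3'' or open ring C.

**Compound list**

1 | succinyl chloride | O=C(Cl)CCC(=O)Cl | starting material
2 | (S)-4-benzyl-1,3-oxazolidin-2-one | O=C1N[C@@H](Cc2ccccc2)CO1 | starting material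
3 | (4S,4'S)-3,3'-butanedioylbis(4-benzyl-1,3-oxazolidin-2-one) | O=C(CCC(=O)N1C(=O)OC[C@@H]1Cc1ccccc1)N1C(=O)OC[C@@H]1Cc1ccccc1 | intermediate
4 | 4-methoxybenzaldehyde | COc1ccc(C=O)cc1 | starting material
5 | 4-(benzyloxy)benzaldehyde | O=Cc1ccc(OCc2ccccc2)cc1 | starting material
6 | dibutylboron aldolate of the mono syn-aldol adduct of 3 with 4 (2S alpha carbon, S carbinol carbon) | COc1ccc([C@@H](OB(CCCC)CCCC)[C@@H](C(=O)N2C(=O)OC[C@@H]2Cc2ccccc2)CC(=O)N2C(=O)OC[C@@H]2Cc2ccccc2)cc1 | intermediate
7 | bis(dibutylboron aldolate) of the double syn-aldol adduct (all four new centres S) | COc1ccc([C@@H](OB(CCCC)CCCC)[C@@H](C(=O)N2C(=O)OC[C@@H]2Cc2ccccc2)[C@H](C(=O)N2C(=O)OC[C@@H]2Cc2ccccc2)[C@H](OB(CCCC)CCCC)c2ccc(OCc3ccccc3)cc2)cc1 | intermediate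
8 | (4S,4'S)-3,3'-{(2S,3S)-2-[(S)-[4-(benzyloxy)phenyl](hydroxy)methyl]-3-[(S)-hydroxy(4-methoxyphenyl)methyl]butanedioyl}bis(4-benzyl-1,3-oxazolidin-2-one) | COc1ccc([C@@H](O)[C@@H](C(=O)N2C(=O)OC[C@@H]2Cc2ccccc2)[C@H](C(=O)N2C(=O)OC[C@@H]2Cc2ccccc2)[C@H](O)c2ccc(OCc3ccccc3)cc2)cc1 | intermediate
9 | (3S,3aS,6S,6aS)-3-[4-(benzyloxy)phenyl]-6-(4-methoxyphenyl)tetrahydro-1H,3H-furo[3,4-c]furan-1,4-dione (cis-fused, both aryl groups exo) | COc1ccc([C@H]2OC(=O)[C@H]3[C@@H]2C(=O)O[C@@H]3c2ccc(OCc3ccccc3)cc2)cc1 | intermediate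
10 | (2S,3S)-2-[(S)-[4-(benzyloxy)phenyl](hydroxy)methyl]-3-[(S)-hydroxy(4-methoxyphenyl)methyl]-1,4-di(morpholin-4-yl)butane-1,4-dione | COc1ccc([C@@H](O)[C@@H](C(=O)N2CCOCC2)[C@H](C(=O)N2CCOCC2)[C@H](O)c2ccc(OCc3ccccc3)cc2)cc1 | intermediate
11 | 3,5-bis(benzyloxy)phenol | Oc1cc(OCc2ccccc2)cc(OCc2ccccc2)c1 | starting material
12 | 2-bromo-3,5-bis(benzyloxy)phenol | Oc1cc(OCc2ccccc2)cc(OCc2ccccc2)c1Br | intermediate
13 | [2-bromo-3,5-bis(benzyloxy)phenoxy]trimethylsilane | C[Si](C)(C)Oc1cc(OCc2ccccc2)cc(OCc2ccccc2)c1Br | intermediate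
14 | lithium 3,5-bis(benzyloxy)-2-(trimethylsilyl)phenoxide | [Li+].[O-]c1cc(OCc2ccccc2)cc(OCc2ccccc2)c1[Si](C)(C)C | intermediate
15 | 3,5-bis(benzyloxy)-2-(trimethylsilyl)phenyl trifluoromethanesulfonate | C[Si](C)(C)c1c(OS(=O)(=O)C(F)(F)F)cc(OCc2ccccc2)cc1OCc1ccccc1 | intermediate
16 | dipotassium dialkoxide of 10 | COc1ccc([C@@H]([O-])[C@@H](C(=O)N2CCOCC2)[C@H](C(=O)N2CCOCC2)[C@H]([O-])c2ccc(OCc3ccccc3)cc2)cc1.[K+].[K+] | intermediate
17 | 3,5-bis(benzyloxy)benzyne | C1#CC(OCc2ccccc2)=CC(OCc2ccccc2)=C1 | intermediate
18 | dipotassium bis-hemiaminalate (both C4 carbons carry O− and morpholin-4-yl; ring stereocentres as in 19) | COc1ccc([C@H]2Oc3cc(OCc4ccccc4)cc(OCc4ccccc4)c3C([O-])(N3CCOCC3)[C@H]2[C@@H]2C([O-])(N3CCOCC3)c3c(OCc4ccccc4)cc(OCc4ccccc4)cc3O[C@@H]2c2ccc(OCc3ccccc3)cc2)cc1.[K+].[K+] | intermediate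
19 | (2S,3S)-5,7-bis(benzyloxy)-3-[(2S,3S)-5,7-bis(benzyloxy)-2-[4-(benzyloxy)phenyl]-4-oxochroman-3-yl]-2-(4-methoxyphenyl)chroman-4-one | COc1ccc([C@H]2Oc3cc(OCc4ccccc4)cc(OCc4ccccc4)c3C(=O)[C@H]2[C@@H]2C(=O)c3c(OCc4ccccc4)cc(OCc4ccccc4)cc3O[C@@H]2c2ccc(OCc3ccccc3)cc2)cc1 | intermediate
20 | Sikokianin A, (2S,3S)-3-[(2S,3S)-5,7-dihydroxy-2-(4-hydroxyphenyl)-4-oxochroman-3-yl]-5,7-dihydroxy-2-(4-methoxyphenyl)chroman-4-one | COc1ccc([C@H]2Oc3cc(O)cc(O)c3C(=O)[C@H]2[C@@H]2C(=O)c3c(O)cc(O)cc3O[C@@H]2c2ccc(O)cc2)cc1 | target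

**Step count.** Total: 7 steps. Longest linear sequence: 5 steps (steps 1, 2, 3, 6, 7); steps 4 and 5 make the aryne precursor.

**Steps most likely to fail**

1. Step 6 (proposed new method). Three processes may go wrong: the aryl anion may be protonated before it reaches the amide carbonyl; the potassium alkoxides may undergo reversible retro-aldol cleavage; and the hemiaminalate may collapse in the flask, after which base could epimerise C3/C3'' or open ring C. The fallback uses known chemistry, sets out from dilactone 9 and comes back at 19, forming the aryl–carbonyl bonds first and the aryl–oxygen bonds second. 5-Fluororesorcinol is benzylated (BnBr, K2CO3, DMF) to 1,3-bis(benzyloxy)-5-fluorobenzene F1. NBS then brominates F1 para to one benzyloxy group and ortho to fluorine, giving 2-bromo-1,5-bis(benzyloxy)-3-fluorobenzene F2. Bromine–lithium exchange (n-BuLi, THF, −78 °C) gives [2,4-bis(benzyloxy)-6-fluorophenyl]lithium F3. Two equivalents of F3 add to the two lactone carbonyls of 9 at −78 °C; the hindered aryllithium and the lactol alkoxides should prevent double addition. After an NH4Cl quench this should give (2S,3S)-1,4-bis[2,4-bis(benzyloxy)-6-fluorophenyl]-2-[(S)-[4-(benzyloxy)phenyl](hydroxy)methyl]-3-[(S)-hydroxy(4-methoxyphenyl)methyl]butane-1,4-dione F4, which may rest as its cyclic hemiketals. Cs2CO3 in DMF then closes both rings C by intramolecular nucleophilic aromatic substitution of each C2 alkoxide on the ortho fluorine, which is activated by the ortho carbonyl, with retention at C2 and C2'', to give 19.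

2. Step 2. The first enolisation may not stop cleanly at the mono-enolate, which would give the symmetric bis-adduct of 4. The first boron aldolate may also lactonise and lose the second auxiliary before the second aldol, or the second aldol may suffer eroded facial selectivity at the hindered enolate. The fallback sets out from 3 and comes back at 9, replacing the one-pot sequence by a stepwise one with a protecting group. The first Evans aldol with 4 is quenched cold and the crude adduct is silylated at once (TESOTf, 2,6-lutidine, CH2Cl2, −78 °C) to the mono-aldol triethylsilyl ether F5. A separate second Evans aldol (Bu2BOTf, iPr2NEt, then 5) gives the hydroxy silyl ether F6. HF·pyridine in THF then removes the silyl group, and both hydroxyls lactonise onto the distal imides to give 9 with release of the auxiliaries.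

3. Step 4. Bromination may take place para to the hydroxyl (between the two benzyloxy groups) or go on to the dibromide. The fallback sets out from 11 and comes back at 15, replacing electrophilic bromination and retro-Brook shift by carbamate-directed ortho-metalation. iPrNCO and Et3N convert 11 into 3,5-bis(benzyloxy)phenyl isopropylcarbamate F7. In situ N-silylation (TBSOTf, TMEDA), lithiation at the position flanked by carbamate and benzyloxy (n-BuLi, TMEDA, −78 °C) and TMSCl give 3,5-bis(benzyloxy)-2-(trimethylsilyl)phenyl isopropylcarbamate F8. Et2NH and DBU in MeCN cleave the carbamate to 3,5-bis(benzyloxy)-2-(trimethylsilyl)phenol F9, which is triflated in the same pot with PhNTf2 to give 15.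

**Further compounds**

F1 | step 6 | 1,3-bis(benzyloxy)-5-fluorobenzene | Fc1cc(OCc2ccccc2)cc(OCc2ccccc2)c1
F2 | step 6 | 2-bromo-1,5-bis(benzyloxy)-3-fluorobenzene | Fc1cc(OCc2ccccc2)cc(OCc2ccccc2)c1Br
F3 | step 6 | [2,4-bis(benzyloxy)-6-fluorophenyl]lithium | [Li]c1c(F)cc(OCc2ccccc2)cc1OCc1ccccc1
F4 | step 6 | (2S,3S)-1,4-bis[2,4-bis(benzyloxy)-6-fluorophenyl]-2-[(S)-[4-(benzyloxy)phenyl](hydroxy)methyl]-3-[(S)-hydroxy(4-methoxyphenyl)methyl]butane-1,4-dione | COc1ccc([C@@H](O)[C@@H](C(=O)c2c(F)cc(OCc3ccccc3)cc2OCc2ccccc2)[C@H](C(=O)c2c(F)cc(OCc3ccccc3)cc2OCc2ccccc2)[C@H](O)c2ccc(OCc3ccccc3)cc2)cc1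
F5 | step 2 | triethylsilyl ether of the mono syn-aldol adduct of 3 with 4 | COc1ccc([C@@H](O[Si](CC)(CC)CC)[C@@H](C(=O)N2C(=O)OC[C@@H]2Cc2ccccc2)CC(=O)N2C(=O)OC[C@@H]2Cc2ccccc2)cc1
F6 | step 2 | double syn-aldol adduct with one triethylsilyl ether and one free hydroxyl | COc1ccc([C@@H](O[Si](CC)(CC)CC)[C@@H](C(=O)N2C(=O)OC[C@@H]2Cc2ccccc2)[C@H](C(=O)N2C(=O)OC[C@@H]2Cc2ccccc2)[C@H](O)c2ccc(OCc3ccccc3)cc2)cc1
F7 | step 4 | 3,5-bis(benzyloxy)phenyl isopropylcarbamate | CC(C)NC(=O)Oc1cc(OCc2ccccc2)cc(OCc2ccccc2)c1
F8 | step 4 | 3,5-bis(benzyloxy)-2-(trimethylsilyl)phenyl isopropylcarbamate | CC(C)NC(=O)Oc1cc(OCc2ccccc2)cc(OCc2ccccc2)c1[Si](C)(C)C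
F9 | step 4 | 3,5-bis(benzyloxy)-2-(trimethylsilyl)phenol | Oc1cc(OCc2ccccc2)cc(OCc2ccccc2)c1[Si](C)(C)C
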